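**Plan**

Numbering (eremophilane): ring A = C1–C5 and C10, ring B = C5–C10; esters at C3 and C9, ketone C8, isopropenyl at C7, C14 = methyl on C5; target read as 3R,4R,5R,7S,9S,10R (trans-decalin, all ring B substituents equatorial).
Retrosynthesis: cut the two ester C–O bonds, then C7–C11 (acetone aldol, dehydration), then the ring B bond C5–C6, then C8–C7 (vinyl Grignard) and C10–C9 (glyoxylate), back to 2-methylcyclohex-2-en-1-one.
Enabling feature: C5 is a quaternary ring-fusion carbon that carries a methyl group, so it is the tertiary radical formed when a hydrogen atom adds to an exocyclic C5=C14 methylene; its ring B neighbour C6 is β to the C8 ketone, so it is the free end of a vinyl ketone. The two carbons have no polar pairing and are joined by a radical.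
Forward: ring A is built first with all of ring B hanging from C10 as an open chain; ring B closes last through C5–C6; the isopropenyl group and the two esters follow.
Stereochemistry: a CBS-derived carbinol steers the hydroboration that sets C3 and C4 and is then oxidised away; C10 by enol protonation, C9 by allylic-strain-controlled enolate hydroxylation, C5 in the ring closure (chair, trans-fusion), C7 by equatorial aldol attack.

Key step: step 10

(TBS = tert-butyldimethylsilyl.)

**Step 1**
Reactants: 1 2-methylcyclohex-2-en-1-one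
Product: 2 (1R)-2-methylcyclohex-2-en-1-ol
Conditions: (S)-2-methyl-CBS-oxazaborolidine (10 mol%), BH3·SMe2, THF, −20 °C; then MeOH
Reagents that add atoms: none
Why: Corey–Bakshi–Shibata reduction, in which the α-methylated alkenyl arm acts as the large group and the ring CH2 as the small one, so hydride should reach one carbonyl face and give the (R)-allylic alcohol by 1,2-reduction.

**Step 2**
Reactants: 2 (1R)-2-methylcyclohex-2-en-1-ol
Product: 3 (1R,3R)-2-methylcyclohexane-1,3-diol
Conditions: BH3·THF (2.5 equiv), THF, 0 °C to rt; then NaOH, H2O2, 0 °C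
Reagents that add atoms: hydrogen peroxide OO
Why: Hydroboration–oxidation, in which the alkoxyborane formed from the free hydroxyl lets borane add syn across the trisubstituted alkene on the face anti to the C–O bond with boron on the less substituted carbon, so the new C3 hydroxyl ends trans to the C4 methyl while the original hydroxyl is cis to it.

**Step 3**
Reactants: 3 (1R,3R)-2-methylcyclohexane-1,3-diol
Product: 4 (1R,2R,3R)-3-(TBSO)-2-methylcyclohexan-1-ol
Conditions: TBSCl (1.05 equiv), imidazole, DMF, −20 to 0 °C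
Reagents that add atoms: tert-butyldimethylsilyl chloride C[Si](C)(Cl)C(C)(C)C
Why: Selective monosilylation, since in the chair with equatorial methyl the hydroxyl trans to the methyl (future C3–O) is equatorial and open while the other is axial and shielded, so the silyl chloride should take the equatorial one.

**Step 4**
Reactants: 4 (1R,2R,3R)-3-(TBSO)-2-methylcyclohexan-1-ol
Product: 5 (2S,3R)-3-(TBSO)-2-methylcyclohexan-1-one
Conditions: Dess–Martin periodinane, NaHCO3, CH2Cl2, 0 °C to rt
Reagents that add atoms: none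
Why: Dess–Martin oxidation of the remaining axial alcohol under buffered, non-enolising conditions removes the relay stereocentre and leaves the C4 methyl (now α to the C5 ketone, trans to the silyloxy group) unepimerised.

**Step 5**
Reactants: 5 (2S,3R)-3-(TBSO)-2-methylcyclohexan-1-one
Product: 8 ethyl (2E)-2-[(3S,4R)-4-(TBSO)-3-methyl-2-oxocyclohexylidene]acetate, via aldol adduct 6 (not isolated), via aldol mesylate 7 (not isolated)
Conditions: LDA (1.05 equiv), THF, −78 °C; ethyl glyoxylate, −78 °C; then MsCl, Et3N, −78 to 0 °C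
Reagents that add atoms: ethyl glyoxylate O=CC(=O)OCC
Why: Directed aldol condensation, in which LDA deprotonates the unhindered C10 methylene (kinetic enolate, C4 untouched), the enolate adds to the aldehyde and the mesylate undergoes E1cB elimination to the doubly activated (E)-alkylidene ketone, erasing both new stereocentres on purpose because C–C bond formation at C10 would enter trans to the C4 methyl.

**Step 6**
Reactants: 8 ethyl (2E)-2-[(3S,4R)-4-(TBSO)-3-methyl-2-oxocyclohexylidene]acetate
Product: 9 ethyl 2-[(1S,3S,4R)-4-(TBSO)-3-methyl-2-oxocyclohexyl]acetate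
Conditions: Zn dust, AcOH, THF, 0 °C to rt
Reagents that add atoms: none
Why: Dissolving-metal reduction of the ene-dicarbonyl unit gives the C10 enol, whose ketonisation by axial protonation should place the acetate arm equatorial and cis to the C4 methyl (the all-equatorial 2,6-cis ketone, also the more stable C10 epimer), under base-free conditions that leave C4 alone.

**Step 7**
Reactants: 9 ethyl 2-[(1S,3S,4R)-4-(TBSO)-3-methyl-2-oxocyclohexyl]acetate
Product: 10 ethyl 2-[(1S,3R,4R)-4-(TBSO)-3-methyl-2-methylidenecyclohexyl]acetate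
Conditions: Zn, CH2Br2, TiCl4, THF/CH2Cl2, 0 °C to rt
Reagents that add atoms: dibromomethane BrCBr
Why: Takai–Lombardo methylenation, whose non-basic zinc/titanium methylene reagent converts the hindered, enolisable ketone into the exocyclic C5=C14 alkene without epimerising C4 or C10 and without touching the ester or the silyl ether.

**Step 8**
Reactants: 10 ethyl 2-[(1S,3R,4R)-4-(TBSO)-3-methyl-2-methylidenecyclohexyl]acetate
Product: 11 ethyl (2S)-2-[(1R,3R,4R)-4-(TBSO)-3-methyl-2-methylidenecyclohexyl]-2-hydroxyacetate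
Conditions: KHMDS, THF, −78 °C; trans-2-(phenylsulfonyl)-3-phenyloxaziridine, −78 °C; then AcOH
Reagents that add atoms: trans-2-(phenylsulfonyl)-3-phenyloxaziridine O1N(S(=O)(=O)c2ccccc2)C1c1ccccc1
Why: Enolate hydroxylation with an N-sulfonyloxaziridine, in which the C10–H bond eclipses the enolate plane (minimised A(1,3) strain) and the oxidant should attack the face flanked by C1H2, away from the bulkier C5(=CH2) side, giving the (2S) alcohol that becomes the equatorial C9–O of ring B.

**Step 9**
Reactants: 11 ethyl (2S)-2-[(1R,3R,4R)-4-(TBSO)-3-methyl-2-methylidenecyclohexyl]-2-hydroxyacetate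
Product: 13 (1S)-1-[(1R,3R,4R)-4-(TBSO)-3-methyl-2-methylidenecyclohexyl]-1-hydroxybut-3-en-2-one, via Weinreb amide 12 (not isolated)
Conditions: N,O-dimethylhydroxylamine hydrochloride, iPrMgCl, THF, −20 °C; then CH2=CHMgBr, −20 to 0 °C; inverse quench into cold 1 M HCl
Reagents that add atoms: vinylmagnesium bromide C=C[Mg]Br
Why: One-pot ester to Weinreb amide to ketone sequence, in which the chelated tetrahedral intermediate stops the Grignard addition at the vinyl ketone, the C9 magnesium alkoxide protects that centre from enolisation and the acidic inverse quench prevents conjugate addition of the released amine.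

**Step 10**
Reactants: 13 (1S)-1-[(1R,3R,4R)-4-(TBSO)-3-methyl-2-methylidenecyclohexyl]-1-hydroxybut-3-en-2-one
Product: 14 (1S,4aR,5R,6R,8aR)-6-(TBSO)-1-hydroxy-4a,5-dimethyloctahydronaphthalen-2(1H)-one
Conditions: Fe(acac)3 (0.5 equiv), PhSiH3 (3 equiv), EtOH/ethylene glycol 5:1, 0.01 M, 60 °C
Reagents that add atoms: none
Why: Fe(acac)3 and PhSiH3 in ethanol give an iron hydride that transfers a hydrogen atom to the terminal CH2 of the electron-rich exocyclic alkene (Markovnikov), creating the C14 methyl and a nucleophilic tertiary radical at C5, which adds to C6, the unsubstituted β-carbon of the vinyl ketone; the α-keto radical at C7 is then reduced by divalent iron to the enolate and protonated by ethanol, returning trivalent iron. The closest known reaction type is the hydrogen-atom-transfer-initiated reductive olefin–enone coupling (Giese addition) in its intramolecular form, as used to close decalins onto quaternary carbons. Ring B closes in the 6-endo-trig mode, because attack at the acyl-bearing α-carbon (5-exo) is disfavoured by polarity and by the bulk of the tertiary radical. The new quaternary centre C5 is controlled by C10: the chain leaves C10 equatorially and folds into a chair with the C9 hydroxyl equatorial, so C6 should bond to the C5 face on the side of H-10 and the methyl should end axial and anti to H-10 (trans-fusion), the equatorial C4 methyl adding little bias. The step needs hydrogen-atom transfer to the 1,1-disubstituted alkene and not to the vinyl ketone, which the electron-rich unhindered methylene secures, and ring closure faster than reduction of the radical, which the six-membered transition state and high dilution secure.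

**Step 11**
Reactants: 14 (1S,4aR,5R,6R,8aR)-6-(TBSO)-1-hydroxy-4a,5-dimethyloctahydronaphthalen-2(1H)-one
Product: 15 (1S,3S,4aR,5R,6R,8aR)-6-(TBSO)-1-hydroxy-3-(2-hydroxypropan-2-yl)-4a,5-dimethyloctahydronaphthalen-2(1H)-one
Conditions: LDA (2.3 equiv), THF, −78 °C; acetone, −78 °C; then AcOH, −78 °C
Reagents that add atoms: acetone CC(C)=O
Why: Dianion aldol addition, in which the C9 lithium alkoxide blocks enolisation toward C9 so the enolate forms toward C7, and acetone should add on the α face away from the axial C5 methyl, placing the new C7 substituent equatorial (also the more stable C7 epimer).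

**Step 12**
Reactants: 15 (1S,3S,4aR,5R,6R,8aR)-6-(TBSO)-1-hydroxy-3-(2-hydroxypropan-2-yl)-4a,5-dimethyloctahydronaphthalen-2(1H)-one
Product: 16 (1S,3S,4aR,5R,6R,8aR)-6-(TBSO)-3-(2-hydroxypropan-2-yl)-4a,5-dimethyl-2-oxodecahydronaphthalen-1-yl (2E)-3-methylpent-2-enoate
Conditions: (E)-3-methylpent-2-enoic acid, DCC, DMAP (10 mol%), CH2Cl2, 0 °C to rt
Reagents that add atoms: (E)-3-methylpent-2-enoic acid CC/C(C)=C/C(=O)O
Why: Steglich esterification, which should acylate the secondary C9 hydroxyl while the tertiary hydroxyl is too hindered to react, with cold carbodiimide activation keeping the E geometry of the enoate.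

**Step 13**
Reactants: 16 (1S,3S,4aR,5R,6R,8aR)-6-(TBSO)-3-(2-hydroxypropan-2-yl)-4a,5-dimethyl-2-oxodecahydronaphthalen-1-yl (2E)-3-methylpent-2-enoate
Product: 17 (1S,3S,4aR,5R,6R,8aR)-6-(TBSO)-4a,5-dimethyl-2-oxo-3-(prop-1-en-2-yl)decahydronaphthalen-1-yl (2E)-3-methylpent-2-enoate
Conditions: SOCl2, pyridine, CH2Cl2, −30 to 0 °C
Reagents that add atoms: none
Why: Kinetically controlled E2 dehydration of the tertiary chlorosulfite, in which six freely rotating methyl hydrogens compete with a single ring hydrogen at C7 whose anti-periplanar alignment pushes both methyls against the ring, so the terminal isopropenyl alkene is expected, and the cold weakly basic medium should not move it into conjugation.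

**Step 14**
Reactants: 17 (1S,3S,4aR,5R,6R,8aR)-6-(TBSO)-4a,5-dimethyl-2-oxo-3-(prop-1-en-2-yl)decahydronaphthalen-1-yl (2E)-3-methylpent-2-enoate
Product: 18 (1S,3S,4aR,5R,6R,8aR)-6-hydroxy-4a,5-dimethyl-2-oxo-3-(prop-1-en-2-yl)decahydronaphthalen-1-yl (2E)-3-methylpent-2-enoate
Conditions: HF·pyridine, pyridine, THF, 0 °C to rt
Reagents that add atoms: none
Why: Fluoride-mediated desilylation under buffered, slightly acidic conditions frees the C3 hydroxyl without the base that would isomerise the α-isopropenyl ketone or cleave the C9 ester.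

**Step 15**
Reactants: 18 (1S,3S,4aR,5R,6R,8aR)-6-hydroxy-4a,5-dimethyl-2-oxo-3-(prop-1-en-2-yl)decahydronaphthalen-1-yl (2E)-3-methylpent-2-enoate
Product: 19 (1S,3S,4aR,5R,6R,8aR)-4a,5-dimethyl-6-{[(2Z)-2-methylbut-2-enoyl]oxy}-2-oxo-3-(prop-1-en-2-yl)decahydronaphthalen-1-yl (2E)-3-methylpent-2-enoate
Conditions: angelic acid, 2,4,6-trichlorobenzoyl chloride, Et3N, toluene, rt; then 18, toluene, 75 °C
Reagents that add atoms: angelic acid C/C=C(/C)C(=O)O
Why: Mixed-anhydride (Yamaguchi-type) acylation without a nucleophilic catalyst, in which the alcohol attacks the unshielded angeloyl carbonyl and the absence of DMAP should avoid Z to E isomerisation to the tiglate.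

**Compound list**

1 | 2-methylcyclohex-2-en-1-one | CC1=CCCCC1=O | starting material
2 | (1R)-2-methylcyclohex-2-en-1-ol | CC1=CCCC[C@H]1O | intermediate
3 | (1R,3R)-2-methylcyclohexane-1,3-diol | CC1[C@H](O)CCC[C@H]1O | intermediate
4 | (1R,2R,3R)-3-[(tert-butyldimethylsilyl)oxy]-2-methylcyclohexan-1-ol | C[C@H]1[C@H](O[Si](C)(C)C(C)(C)C)CCC[C@H]1O | intermediate
5 | (2S,3R)-3-[(tert-butyldimethylsilyl)oxy]-2-methylcyclohexan-1-one | C[C@H]1[C@H](O[Si](C)(C)C(C)(C)C)CCCC1=O | intermediate
6 | ethyl 2-[(3S,4R)-4-[(tert-butyldimethylsilyl)oxy]-3-methyl-2-oxocyclohexyl]-2-hydroxyacetate (aldol adduct, present as lithium alkoxide, mixture at the two new centres) | C[C@H]1[C@H](O[Si](C)(C)C(C)(C)C)CCC(C(O)C(=O)OCC)C1=O | intermediate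
7 | ethyl 2-[(3S,4R)-4-[(tert-butyldimethylsilyl)oxy]-3-methyl-2-oxocyclohexyl]-2-[(methylsulfonyl)oxy]acetate (aldol mesylate, mixture at the two new centres) | C[C@H]1[C@H](O[Si](C)(C)C(C)(C)C)CCC(C(OS(C)(=O)=O)C(=O)OCC)C1=O | intermediate
8 | ethyl (2E)-2-[(3S,4R)-4-[(tert-butyldimethylsilyl)oxy]-3-methyl-2-oxocyclohexylidene]acetate | C[C@H]1[C@H](O[Si](C)(C)C(C)(C)C)CC/C(=C\C(=O)OCC)C1=O | intermediate
9 | ethyl 2-[(1S,3S,4R)-4-[(tert-butyldimethylsilyl)oxy]-3-methyl-2-oxocyclohexyl]acetate | C[C@H]1[C@H](O[Si](C)(C)C(C)(C)C)CC[C@@H](CC(=O)OCC)C1=O | intermediate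
10 | ethyl 2-[(1S,3R,4R)-4-[(tert-butyldimethylsilyl)oxy]-3-methyl-2-methylidenecyclohexyl]acetate | C[C@H]1[C@H](O[Si](C)(C)C(C)(C)C)CC[C@@H](CC(=O)OCC)C1=C | intermediate
11 | ethyl (2S)-2-[(1R,3R,4R)-4-[(tert-butyldimethylsilyl)oxy]-3-methyl-2-methylidenecyclohexyl]-2-hydroxyacetate | C[C@H]1[C@H](O[Si](C)(C)C(C)(C)C)CC[C@@H]([C@H](O)C(=O)OCC)C1=C | intermediate
12 | (2S)-2-[(1R,3R,4R)-4-[(tert-butyldimethylsilyl)oxy]-3-methyl-2-methylidenecyclohexyl]-2-hydroxy-N-methoxy-N-methylacetamide (Weinreb amide) | C[C@H]1[C@H](O[Si](C)(C)C(C)(C)C)CC[C@@H]([C@H](O)C(=O)N(C)OC)C1=C | intermediate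
13 | (1S)-1-[(1R,3R,4R)-4-[(tert-butyldimethylsilyl)oxy]-3-methyl-2-methylidenecyclohexyl]-1-hydroxybut-3-en-2-one | C[C@H]1[C@H](O[Si](C)(C)C(C)(C)C)CC[C@@H]([C@H](O)C(=O)C=C)C1=C | intermediate
14 | (1S,4aR,5R,6R,8aR)-6-[(tert-butyldimethylsilyl)oxy]-1-hydroxy-4a,5-dimethyloctahydronaphthalen-2(1H)-one | C1C[C@]2(C)[C@@H](C)[C@H](O[Si](C)(C)C(C)(C)C)CC[C@H]2[C@H](O)C1=O | intermediate
15 | (1S,3S,4aR,5R,6R,8aR)-6-[(tert-butyldimethylsilyl)oxy]-1-hydroxy-3-(2-hydroxypropan-2-yl)-4a,5-dimethyloctahydronaphthalen-2(1H)-one | CC(C)(O)[C@@H]1C[C@]2(C)[C@@H](C)[C@H](O[Si](C)(C)C(C)(C)C)CC[C@H]2[C@H](O)C1=O | intermediate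
16 | (1S,3S,4aR,5R,6R,8aR)-6-[(tert-butyldimethylsilyl)oxy]-3-(2-hydroxypropan-2-yl)-4a,5-dimethyl-2-oxodecahydronaphthalen-1-yl (2E)-3-methylpent-2-enoate | CC(C)(O)[C@@H]1C[C@]2(C)[C@@H](C)[C@H](O[Si](C)(C)C(C)(C)C)CC[C@H]2[C@H](OC(=O)/C=C(\C)CC)C1=O | intermediate
17 | (1S,3S,4aR,5R,6R,8aR)-6-[(tert-butyldimethylsilyl)oxy]-4a,5-dimethyl-2-oxo-3-(prop-1-en-2-yl)decahydronaphthalen-1-yl (2E)-3-methylpent-2-enoate | C=C(C)[C@@H]1C[C@]2(C)[C@@H](C)[C@H](O[Si](C)(C)C(C)(C)C)CC[C@H]2[C@H](OC(=O)/C=C(\C)CC)C1=O | intermediate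
18 | (1S,3S,4aR,5R,6R,8aR)-6-hydroxy-4a,5-dimethyl-2-oxo-3-(prop-1-en-2-yl)decahydronaphthalen-1-yl (2E)-3-methylpent-2-enoate | C=C(C)[C@@H]1C[C@]2(C)[C@@H](C)[C@H](O)CC[C@H]2[C@H](OC(=O)/C=C(\C)CC)C1=O | intermediate
19 | (1S,3S,4aR,5R,6R,8aR)-4a,5-dimethyl-6-{[(2Z)-2-methylbut-2-enoyl]oxy}-2-oxo-3-(prop-1-en-2-yl)decahydronaphthalen-1-yl (2E)-3-methylpent-2-enoate | C=C(C)[C@@H]1C[C@]2(C)[C@@H](C)[C@H](OC(=O)/C(C)=C\C)CC[C@H]2[C@H](OC(=O)/C=C(\C)CC)C1=O | target

**Total step count:** 15
**Longest linear sequence:** 15 steps (fully linear)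

**Steps most likely to fail**

Step 10. The tertiary radical or the vinyl ketone may be reduced by the hydride source before ring closure, and face selectivity at C5 may be incomplete (cis-fused isomer). The fallback makes the same C5 radical without a hydride donor. It sets out from 13: epoxidation of the exocyclic alkene with mCPBA gives the spiro-epoxide F1 (either epimer serves, since the radical is planar). Cp2TiCl (trivalent titanium, from Cp2TiCl2 and Zn, THF) opens it reductively at the more substituted carbon, and the tertiary radical closes 6-endo onto the vinyl ketone to give the hydroxymethyl decalone F2. The primary alcohol is converted under Appel conditions (PPh3, I2, imidazole) to the neopentyl iodide F3, and Bu3SnH/AIBN reduction comes back to the route at 14.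

Step 13. Elimination may go toward C7 (conjugated isopropylidene ketone), or the isopropenyl double bond may later drift into conjugation. The fallback introduces the isopropenyl group as such and sets out from 14: LDA (2.2 equiv) and TMSCl give the bis(trimethylsilyl) enol ether F4. Pd2(dba)3/P(t-Bu)3-catalysed coupling of the tin enolate formed in situ with Bu3SnF and 2-bromopropene, followed by aqueous work-up, gives the isopropenyl hydroxy ketone F5. Steglich esterification of F5 with (E)-3-methylpent-2-enoic acid comes back to the route at 17.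

Step 8. Facial selectivity in the oxidation of the acyclic ester enolate may be low or reversed, giving the C9 epimer. The fallback sets the centre by substitution with inversion and sets out from 10: the same enolate oxidation is run, and the (2R)-hydroxy ester F6 is treated under Mitsunobu conditions (4-nitrobenzoic acid, PPh3, DIAD) to give the inverted 4-nitrobenzoate F7. Ethanolysis (K2CO3, EtOH) comes back to the route at 11.

**Further compounds**

F1 | step 10 | spiro-epoxide of 13: (1S)-1-hydroxy-1-[7-(tert-butyldimethylsilyloxy)-8-methyl-1-oxaspiro[2.5]octan-4-yl]but-3-en-2-one, ring centres as in 13, either configuration at the spiro carbon | C[C@H]1[C@H](O[Si](C)(C)C(C)(C)C)CC[C@@H]([C@H](O)C(=O)C=C)C12CO2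
F2 | step 10 | 6-(tert-butyldimethylsilyloxy)-1-hydroxy-4a-(hydroxymethyl)-5-methyloctahydronaphthalen-2(1H)-one, configuration as in 14 | C1C[C@]2(CO)[C@@H](C)[C@H](O[Si](C)(C)C(C)(C)C)CC[C@H]2[C@H](O)C1=O
F3 | step 10 | 6-(tert-butyldimethylsilyloxy)-1-hydroxy-4a-(iodomethyl)-5-methyloctahydronaphthalen-2(1H)-one, configuration as in 14 | C1C[C@]2(CI)[C@@H](C)[C@H](O[Si](C)(C)C(C)(C)C)CC[C@H]2[C@H](O)C1=O
F4 | step 13 | bis(trimethylsilyl) derivative of 14: C9 trimethylsilyl ether and C7=C8 trimethylsilyl enol ether | C=1C[C@]2(C)[C@@H](C)[C@H](O[Si](C)(C)C(C)(C)C)CC[C@H]2[C@H](O[Si](C)(C)C)C=1O[Si](C)(C)C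
F5 | step 13 | (1S,3S,4aR,5R,6R,8aR)-6-[(tert-butyldimethylsilyl)oxy]-1-hydroxy-4a,5-dimethyl-3-(prop-1-en-2-yl)octahydronaphthalen-2(1H)-one | C=C(C)[C@@H]1C[C@]2(C)[C@@H](C)[C@H](O[Si](C)(C)C(C)(C)C)CC[C@H]2[C@H](O)C1=O
F6 | step 8 | ethyl (2R)-2-[(1R,3R,4R)-4-[(tert-butyldimethylsilyl)oxy]-3-methyl-2-methylidenecyclohexyl]-2-hydroxyacetate | C[C@H]1[C@H](O[Si](C)(C)C(C)(C)C)CC[C@@H]([C@@H](O)C(=O)OCC)C1=C
F7 | step 8 | ethyl (2S)-2-[(1R,3R,4R)-4-[(tert-butyldimethylsilyl)oxy]-3-methyl-2-methylidenecyclohexyl]-2-[(4-nitrobenzoyl)oxy]acetate | C[C@H]1[C@H](O[Si](C)(C)C(C)(C)C)CC[C@@H]([C@H](OC(=O)c2ccc(cc2)[N+](=O)[O-])C(=O)OCC)C1=C
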